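**Retrosynthetic overview**
- The target comes from its tri-O-benzyl ether by one global hydrogenolysis.
- Key disconnection, aryl–C1: the β-carbon of the C3 ketone is used as a nucleophile (ketone homoenolate, in the form of a cyclopropanol) against an aryl bromide in a Pd-catalysed ring-opening arylation.
- The cyclopropanol comes from an (R)-β-hydroxy ester by Kulinkovich cyclopropanation; C1 and C2 come from EtMgBr.
- The (R)-β-hydroxy ester comes from a β-keto ester by Noyori hydrogenation (sets C5); the keto ester comes from dibenzylated 5-hydroxyvanillin by Wittig olefination and C=C hydrogenation.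
- Rings: both arenes are bought; the only ring made is the cyclopropane (step 5), which is opened again in step 6.

Assumption: 5-hydroxyvanillin, the acetoacetate Wittig ylide and 4-benzyloxy-3-methoxybromobenzene are bought as catalogue compounds; the route is a proposal and the ee is an expected value.

**Step 1**
Reactants: 1 3,4-dihydroxy-5-methoxybenzaldehyde
Product: 2 3,4-bis(benzyloxy)-5-methoxybenzaldehyde
Conditions: BnBr (2.3 equiv), K2CO3 (3 equiv), DMF, 60 °C
Reagents that add atoms: benzyl bromide, BrCc1ccccc1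
Why: Williamson ether synthesis, in which carbonate deprotonates both phenols and the phenoxides displace bromide by SN2 while the aldehyde is inert.

**Step 2**
Reactants: 2 3,4-bis(benzyloxy)-5-methoxybenzaldehyde; 3 ethyl 3-oxo-4-(triphenylphosphoranylidene)butanoate
Product: 5 ethyl (4E)-5-[3,4-bis(benzyloxy)-5-methoxyphenyl]-3-oxopent-4-enoate, via sodium ylide anion 4 (not isolated)
Conditions: 3, NaH (1.1 equiv), THF, 0 °C; then 2, rt to 45 °C; then 1 M HCl
Reagents that add atoms: none
Why: Wittig olefination, in which NaH removes the acidic C2 proton of 3 to give ylide anion 4, which is far more nucleophilic at the ylide carbon than neutral keto-stabilised 3 and converts the aldehyde into the conjugated E-alkene with loss of Ph3PO.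

**Step 3**
Reactants: 5 ethyl (4E)-5-[3,4-bis(benzyloxy)-5-methoxyphenyl]-3-oxopent-4-enoate
Product: 6 ethyl 5-[3,4-bis(benzyloxy)-5-methoxyphenyl]-3-oxopentanoate
Conditions: H2 (1 atm), 10% Pd/C, Ph2S (0.01 equiv), EtOAc, rt
Reagents that add atoms: none
Why: Chemoselective catalytic hydrogenation, since Pd/C poisoned with Ph2S still saturates the conjugated C=C but no longer cleaves aryl benzyl ethers or reduces the ketone.

**Step 4**
Reactants: 6 ethyl 5-[3,4-bis(benzyloxy)-5-methoxyphenyl]-3-oxopentanoate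
Product: 7 ethyl (3R)-5-[3,4-bis(benzyloxy)-5-methoxyphenyl]-3-hydroxypentanoate
Conditions: RuCl2[(R)-BINAP] (0.5 mol %), H2 (50 atm), EtOH, 50 °C
Reagents that add atoms: none
Why: Noyori asymmetric hydrogenation of a β-keto ester, in which the ester chelates ruthenium and (R)-BINAP directs hydride to one face of the ketone to set the (R)-carbinol that becomes C5 (expected ee at least 97%), with the benzyl ethers untouched.

**Step 5**
Reactants: 7 ethyl (3R)-5-[3,4-bis(benzyloxy)-5-methoxyphenyl]-3-hydroxypentanoate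
Product: 8 1-[(2R)-4-[3,4-bis(benzyloxy)-5-methoxyphenyl]-2-hydroxybutyl]cyclopropan-1-ol
Conditions: EtMgBr (4 equiv, slow addition), Ti(OiPr)4 (30 mol %), THF, 0 °C to rt; then cold 1 M HCl
Reagents that add atoms: ethylmagnesium bromide, CC[Mg]Br
Why: Kulinkovich cyclopropanation, in which EtMgBr and Ti(OiPr)4 form a titanacyclopropane that adds twice to the ester carbon as a 1,2-dicarbanion, while the first equivalent of EtMgBr only turns the free hydroxyl into its alkoxide (as happens with lactone substrates), so the stereocenter is untouched.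

**Step 6**
Reactants: 8 1-[(2R)-4-[3,4-bis(benzyloxy)-5-methoxyphenyl]-2-hydroxybutyl]cyclopropan-1-ol; 9 1-(benzyloxy)-4-bromo-2-methoxybenzene
Product: 10 (5R)-1-[4-(benzyloxy)-3-methoxyphenyl]-7-[3,4-bis(benzyloxy)-5-methoxyphenyl]-5-hydroxyheptan-3-one
Conditions: Pd(OAc)2 (5 mol %), XPhos (10 mol %), Cs2CO3 (1.5 equiv), toluene, 60 °C
Reagents that add atoms: none
Why: Palladium-catalysed ring-opening cross-coupling of a cyclopropanol used as a ketone homoenolate, in which 9 adds oxidatively to zerovalent palladium, the cyclopropoxide undergoes strain-driven β-carbon elimination to put palladium on C1, and reductive elimination (favoured over β-hydride elimination by bulky XPhos) forms the aryl–C1 bond and frees the C3 ketone without touching the C5 stereocenter.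

**Step 7**
Reactants: 10 (5R)-1-[4-(benzyloxy)-3-methoxyphenyl]-7-[3,4-bis(benzyloxy)-5-methoxyphenyl]-5-hydroxyheptan-3-one
Product: 11 (5R)-7-(3,4-dihydroxy-5-methoxyphenyl)-5-hydroxy-1-(4-hydroxy-3-methoxyphenyl)heptan-3-one
Conditions: H2 (1 atm), 10% Pd/C, EtOAc/MeOH, rt
Reagents that add atoms: none
Why: Catalytic hydrogenolysis of the three aryl benzyl ethers under neutral conditions, which leaves the aliphatic ketone, the secondary alcohol and the C5 stereocenter unchanged.

**Compound list**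
1 | 3,4-dihydroxy-5-methoxybenzaldehyde (5-hydroxyvanillin) | O=Cc1cc(O)c(O)c(OC)c1 | starting material
2 | 3,4-bis(benzyloxy)-5-methoxybenzaldehyde | O=Cc1cc(OCc2ccccc2)c(OCc2ccccc2)c(OC)c1 | intermediate
3 | ethyl 3-oxo-4-(triphenylphosphoranylidene)butanoate | CCOC(=O)CC(=O)C=P(c1ccccc1)(c1ccccc1)c1ccccc1 | starting material
4 | sodium ylide anion (sodium salt of 3 deprotonated at C2) | CCOC(=O)[CH-]C(=O)C=P(c1ccccc1)(c1ccccc1)c1ccccc1.[Na+] | intermediate
5 | ethyl (4E)-5-[3,4-bis(benzyloxy)-5-methoxyphenyl]-3-oxopent-4-enoate | CCOC(=O)CC(=O)/C=C/c1cc(OCc2ccccc2)c(OCc2ccccc2)c(OC)c1 | intermediate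
6 | ethyl 5-[3,4-bis(benzyloxy)-5-methoxyphenyl]-3-oxopentanoate | CCOC(=O)CC(=O)CCc1cc(OCc2ccccc2)c(OCc2ccccc2)c(OC)c1 | intermediate
7 | ethyl (3R)-5-[3,4-bis(benzyloxy)-5-methoxyphenyl]-3-hydroxypentanoate | CCOC(=O)C[C@H](O)CCc1cc(OCc2ccccc2)c(OCc2ccccc2)c(OC)c1 | intermediate
8 | 1-[(2R)-4-[3,4-bis(benzyloxy)-5-methoxyphenyl]-2-hydroxybutyl]cyclopropan-1-ol | OC1(C[C@H](O)CCc2cc(OCc3ccccc3)c(OCc3ccccc3)c(OC)c2)CC1 | intermediate
9 | 1-(benzyloxy)-4-bromo-2-methoxybenzene | COc1cc(Br)ccc1OCc1ccccc1 | starting material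
10 | (5R)-1-[4-(benzyloxy)-3-methoxyphenyl]-7-[3,4-bis(benzyloxy)-5-methoxyphenyl]-5-hydroxyheptan-3-one | COc1cc(CCC(=O)C[C@H](O)CCc2cc(OCc3ccccc3)c(OCc3ccccc3)c(OC)c2)ccc1OCc1ccccc1 | intermediate
11 | (5R)-7-(3,4-dihydroxy-5-methoxyphenyl)-5-hydroxy-1-(4-hydroxy-3-methoxyphenyl)heptan-3-one | COc1cc(CCC(=O)C[C@H](O)CCc2cc(O)c(O)c(OC)c2)ccc1O | target

**Step count**
Total: 7 steps. Longest linear sequence: 7 steps (1 → 2 → 5 → 6 → 7 → 8 → 10 → 11).

**Steps most likely to fail, with fallbacks**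

Most at risk is step 6. The palladium homoenolate may undergo β-hydride elimination to the vinyl ketone, which the free C5 hydroxyl can then close by oxa-Michael addition, or carbonate may dehydrate or retro-aldolise 10. The fallback uses a second ketone-homoenolate equivalent, a secondary allylic alcohol in a Heck arylation, with the C5 hydroxyl masked. It sets out from 7. TBSCl and imidazole in DMF give ethyl (3R)-5-[3,4-bis(benzyloxy)-5-methoxyphenyl]-3-[(tert-butyldimethylsilyl)oxy]pentanoate F1. Reduction with i-Bu2AlH in CH2Cl2 at −78 °C gives (3R)-5-[3,4-bis(benzyloxy)-5-methoxyphenyl]-3-[(tert-butyldimethylsilyl)oxy]pentanal F2. CH2=CHMgBr in THF at −78 °C gives (5R)-7-[3,4-bis(benzyloxy)-5-methoxyphenyl]-5-[(tert-butyldimethylsilyl)oxy]hept-1-en-3-ol F3 as a mixture of C3 epimers, which does not matter because C3 becomes the ketone. Heck arylation of F3 with 9 (Pd(OAc)2, Bu4NCl, NaHCO3, DMF, 80 °C), where β-hydride elimination towards the carbinol carbon is the productive path, gives (5R)-1-[4-(benzyloxy)-3-methoxyphenyl]-7-[3,4-bis(benzyloxy)-5-methoxyphenyl]-5-[(tert-butyldimethylsilyl)oxy]heptan-3-one F4. HF·pyridine in THF removes the silyl group and the route is back at 10.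

Second is step 5. The magnesium or titanium alkoxide of the free β-hydroxyl may slow the titanium cycle or open a retro-aldol path. The fallback masks the hydroxyl for the cyclopropanation only. It sets out from 7. TESCl and imidazole in CH2Cl2 give ethyl (3R)-5-[3,4-bis(benzyloxy)-5-methoxyphenyl]-3-[(triethylsilyl)oxy]pentanoate F5. Kulinkovich cyclopropanation (EtMgBr 2.5 equiv, Ti(OiPr)4 20 mol %, THF) gives 1-[(2R)-4-[3,4-bis(benzyloxy)-5-methoxyphenyl]-2-[(triethylsilyl)oxy]butyl]cyclopropan-1-ol F6. PPTS in MeOH at 0 °C cleaves the silyl ether and the route is back at 8.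

Third is step 3. The poisoned catalyst may still remove some aryl benzyl ethers, or may stop short of full C=C reduction. The fallback never makes the alkene and builds the C6–C7 bond by alkylation, so it bypasses steps 2 and 3. It sets out from 2. NaBH4 in MeOH gives [3,4-bis(benzyloxy)-5-methoxyphenyl]methanol F7. Concentrated HCl in CH2Cl2 at rt gives 1,2-bis(benzyloxy)-5-(chloromethyl)-3-methoxybenzene F8. NaH and then n-BuLi in THF at 0 °C convert ethyl acetoacetate into ethyl acetoacetate sodium lithium dianion F9, which is alkylated at its terminal carbon by F8. Acidic work-up then gives the keto ester and the route is back at 6.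

**Further compounds**
F1 | step 6 | ethyl (3R)-5-[3,4-bis(benzyloxy)-5-methoxyphenyl]-3-[(tert-butyldimethylsilyl)oxy]pentanoate | CCOC(=O)C[C@H](O[Si](C)(C)C(C)(C)C)CCc1cc(OCc2ccccc2)c(OCc2ccccc2)c(OC)c1
F2 | step 6 | (3R)-5-[3,4-bis(benzyloxy)-5-methoxyphenyl]-3-[(tert-butyldimethylsilyl)oxy]pentanal | O=CC[C@H](O[Si](C)(C)C(C)(C)C)CCc1cc(OCc2ccccc2)c(OCc2ccccc2)c(OC)c1
F3 | step 6 | (5R)-7-[3,4-bis(benzyloxy)-5-methoxyphenyl]-5-[(tert-butyldimethylsilyl)oxy]hept-1-en-3-ol (C3 epimer mixture) | C=CC(O)C[C@H](O[Si](C)(C)C(C)(C)C)CCc1cc(OCc2ccccc2)c(OCc2ccccc2)c(OC)c1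
F4 | step 6 | (5R)-1-[4-(benzyloxy)-3-methoxyphenyl]-7-[3,4-bis(benzyloxy)-5-methoxyphenyl]-5-[(tert-butyldimethylsilyl)oxy]heptan-3-one | COc1cc(CCC(=O)C[C@H](O[Si](C)(C)C(C)(C)C)CCc2cc(OCc3ccccc3)c(OCc3ccccc3)c(OC)c2)ccc1OCc1ccccc1
F5 | step 5 | ethyl (3R)-5-[3,4-bis(benzyloxy)-5-methoxyphenyl]-3-[(triethylsilyl)oxy]pentanoate | CCOC(=O)C[C@H](O[Si](CC)(CC)CC)CCc1cc(OCc2ccccc2)c(OCc2ccccc2)c(OC)c1
F6 | step 5 | 1-[(2R)-4-[3,4-bis(benzyloxy)-5-methoxyphenyl]-2-[(triethylsilyl)oxy]butyl]cyclopropan-1-ol | OC1(C[C@H](O[Si](CC)(CC)CC)CCc2cc(OCc3ccccc3)c(OCc3ccccc3)c(OC)c2)CC1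
F7 | step 3 | [3,4-bis(benzyloxy)-5-methoxyphenyl]methanol | OCc1cc(OCc2ccccc2)c(OCc2ccccc2)c(OC)c1
F8 | step 3 | 1,2-bis(benzyloxy)-5-(chloromethyl)-3-methoxybenzene | ClCc1cc(OCc2ccccc2)c(OCc2ccccc2)c(OC)c1
F9 | step 3 | ethyl acetoacetate sodium lithium dianion | CCOC(=O)[CH-]C(=O)[CH2-].[Na+].[Li+]
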